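**Plan**

1. Retrosynthesis: the C15 aldehyde and the C16 acetate are set last. The five-membered ring C16–O–C11–C12–C13 is cut at O–C11 back to a cyclobutanone (C16=O bridging C11 and C13, a bicyclo[3.1.1]heptan-6-one). C16–C13 and C11–C12 are then cut by a retro-[2+2] to a ketene on the C9 arm and a vinyl sulfide on C14, and C8–C14 by a retro-Claisen to an allyl enol ether of a C8 ketone made from (+)-sclareolide.
2. Enabling feature: the oxygen on C11 and C16 on C13 are cis-1,3-diaxial (β) on the chair of ring C (C8, C9, C11, C12, C13, C14). The lactol ring is therefore a cyclobutanone plus one inserted oxygen, and C16 of the resulting γ-lactone is one hydride below the acetoxy acetal.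
3. Forward: rings A and B come from sclareolide; Wittig olefination and Claisen rearrangement make quaternary C8 and C14; the ketene–vinyl sulfide [2+2] closes ring C and the four-membered ring together; Baeyer–Villiger oxygen insertion enlarges the four- to the five-membered ring; lactol formation, acetylation and C15 oxidation finish.
4. Stereochemistry: C5, C9 and C10 come from sclareolide. C8 and C14 come from the chair Claisen transition state (bond formation anti to the axial C10 methyl, E,E geometry). C11 and C13 come from the diaxial β mode of the [2+2]. The C11–O bond forms with retention in the oxygen insertion, and C16 is set by exo acetylation.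

Key step: step 14

Remark on the chemistry: atoms are numbered as in the spongian skeleton (C1–C10 decalin, C20 on C10, C17 on C8, ring C = C8, C9, C11, C12, C13, C14, C15 on C14, C16 on C13); β is the face of the C10 methyl group. (E)-But-2-ene-1,4-diol is taken as a commercial compound.

Step 1
Reactants: 1 (+)-sclareolide
Product: 3 methyl 8α-hydroxy ester, via potassium carboxylate 2 (not isolated)
Conditions: KOH, MeOH/H2O, reflux; evaporation; MeI, DMF, rt
Reagents that add atoms: potassium hydroxide [K+].[OH-]; iodomethane CI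
Why: Saponification opens the γ-lactone and the carboxylate is O-methylated by an SN2 reaction before it can re-close, leaving the tertiary 8α-alcohol free and no stereocenter touched.

Step 2
Reactants: 3 methyl 8α-hydroxy ester
Product: 4 exocyclic alkene ester
Conditions: SOCl2, pyridine, CH2Cl2, −78 °C
Reagents that add atoms: none
Why: Low-temperature dehydration of the tertiary alcohol through its chlorosulfite (E2-type elimination) should give mainly the exocyclic alkene, the endocyclic isomers being removed after step 3; no stereocenter is formed.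

Step 3
Reactants: 4 exocyclic alkene ester
Product: 6 C8 keto ester, via ozonide 5 (not isolated)
Conditions: O3, CH2Cl2, −78 °C; then Me2S, −78 °C to rt
Reagents that add atoms: ozone [O-][O+]=O
Why: Ozonolysis of the 1,1-disubstituted alkene with reductive work-up gives the C8 ketone, and the epimerizable C9 keeps its more stable equatorial side chain.

Step 4
Reactants: 7 (E)-but-2-ene-1,4-diol
Product: 8 (E)-4-(benzyloxy)but-2-en-1-ol
Conditions: NaH, BnBr, THF, 0 °C to rt (diol in excess)
Reagents that add atoms: benzyl bromide BrCc1ccccc1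
Why: Williamson etherification of the mono-alkoxide of the symmetric diol gives the mono-benzyl ether with the E double bond unchanged.

Step 5
Reactants: 8 (E)-4-(benzyloxy)but-2-en-1-ol
Product: 10 alkoxymethyl phosphonium chloride, via chloromethyl ether 9 (not isolated)
Conditions: paraformaldehyde, HCl (g), CH2Cl2, 0 °C; concentration; PPh3, toluene, 50 °C
Reagents that add atoms: formaldehyde (as paraformaldehyde) C=O; hydrogen chloride Cl; triphenylphosphine c1ccccc1P(c1ccccc1)c1ccccc1
Why: Chloromethylation of the primary alcohol followed by SN2 quaternization of triphenylphosphine gives the salt needed for a Wittig alkoxymethylenation.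

Step 6
Reactants: 6 C8 keto ester; 10 alkoxymethyl phosphonium chloride
Product: 13 C17 aldehyde, via phosphorus ylide 11 (not isolated), via allyl enol ether 12 (not isolated)
Conditions: 10, KN(SiMe3)2, THF, −78 to 0 °C; 6, 0 °C to rt; filtration through basic alumina; toluene, 150 °C, sealed tube
Reagents that add atoms: none
Why: Wittig olefination gives the allyl enol ether, mainly with oxygen anti to C9 to avoid allylic 1,3-strain, and its Claisen rearrangement through a chair transition state with bond formation on the equatorial α face of C8 (anti to the axial C10 methyl) sets quaternary C8 with a β-formyl group and C14 as in the target.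

Step 7
Reactants: 13 C17 aldehyde
Product: 14 C17 alcohol
Conditions: NaBH4, MeOH/THF, −20 °C; used directly
Reagents that add atoms: none
Why: Borohydride reduces only the neopentyl aldehyde and leaves the methyl ester, creating no stereocenter.

Step 8
Reactants: 14 C17 alcohol
Product: 15 isovalerate
Conditions: 3-methylbutanoyl chloride, pyridine, DMAP (cat.), CH2Cl2, 0 °C to rt
Reagents that add atoms: 3-methylbutanoyl chloride CC(C)CC(Cl)=O
Why: DMAP-catalysed acylation of the primary neopentyl alcohol installs the ester of the target before the hydroxy ester can lactonize.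

Step 9
Reactants: 15 isovalerate
Product: 16 C12 phenyl sulfide
Conditions: PhSH, AIBN (cat.), toluene, 80 °C
Reagents that add atoms: benzenethiol Sc1ccccc1
Why: Radical thiol–ene addition places sulfur on the terminal carbon C12 (anti-Markovnikov) without touching the esters or the benzyl ether.

Step 10
Reactants: 16 C12 phenyl sulfide
Product: 18 vinyl sulfide, via α-chloro sulfide 17 (not isolated)
Conditions: N-chlorosuccinimide, CH2Cl2, 0 °C to rt; then DBU, 40 °C
Reagents that add atoms: none
Why: Chlorination of the sulfide at its only α-CH2 (C12) and E2 dehydrochlorination give the electron-rich vinyl sulfide, whose sulfur will steer the regiochemistry of the cycloaddition; the alkene geometry is of no consequence.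

Step 11
Reactants: 18 vinyl sulfide
Product: 19 carboxylic acid
Conditions: LiI, EtOAc, reflux; then 1 M HCl work-up
Reagents that add atoms: none
Why: Iodide cleaves the methyl ester by SN2 attack at the methyl group, a path closed to the neopentyl isovalerate and the benzyl ether.

Step 12
Reactants: 19 carboxylic acid
Product: 22 12-phenylthio cyclobutanone, via acid chloride 20 (not isolated), via ketene 21 (not isolated)
Conditions: 1-chloro-N,N,2-trimethylprop-1-en-1-amine, CH2Cl2, 0 °C to rt; then slow addition to Et3N, toluene, 110 °C, high dilution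
Reagents that add atoms: none
Why: Dehydrochlorination of the acid chloride gives an aldoketene whose central carbon C16 is attacked by the nucleophilic β-carbon C13 of the vinyl sulfide, and the sulfur-stabilized cation at C12 then closes onto C11, so that this intramolecular ketene–alkene [2+2] cycloaddition forms ring C and the four-membered ring in the crossed (bicyclo[3.1.1]) sense with C11 and C13 forced cis-diaxial on the β face of the chair of ring C.

Step 13
Reactants: 22 12-phenylthio cyclobutanone
Product: 23 cyclobutanone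
Conditions: Raney Ni (W-2, deactivated in acetone), acetone/EtOH, rt
Reagents that add atoms: none
Why: Hydrogenolysis of the C–S bond removes the steering group and leaves C12 as CH2, the deactivated catalyst sparing the ketone and the benzyl ether; no stereocenter is affected.

Step 14
Reactants: 23 cyclobutanone
Product: 24 γ-lactone
Conditions: mCPBA, NaHCO3, CH2Cl2, 0 °C to rt
Reagents that add atoms: 3-chloroperbenzoic acid OOC(=O)c1cccc(Cl)c1
Why: The peracid adds to the strained carbonyl C16 from the exo face (anti to the axial C17 arm) to give the Criegee adduct, and a concerted 1,2-shift of the C16–C11 bond to the peroxide oxygen with loss of 3-chlorobenzoate inserts one oxygen between C16 and C11. The closest known reaction type is the Baeyer–Villiger oxidation of fused and bridged bicyclic cyclobutanones to γ-lactones. No ring is closed: the four-membered ring C16–C11–C12–C13 is enlarged to the five-membered ring C16–O–C11–C12–C13 by atom insertion. C11 migrates with retention, so the 11β C–O bond takes the place of the 11β C–C16 bond fixed in step 12, and no other stereocenter is touched. The step needs regioselectivity between the two bridgehead CH carbons C11 and C13 and chemoselectivity for the cyclobutanone over two esters and a benzyl ether. Migration of C11 should be favored because its bond to C16 is syn-axial to the C10 methyl and to C17 (more strain released), because the perester residue of the Criegee adduct is pushed to the less crowded C13 side and so lies antiperiplanar to C16–C11, and because C13 is slightly deactivated by the oxygen on C15; ring strain makes the cyclobutanone far more reactive than any other group present.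

Step 15
Reactants: 24 γ-lactone
Product: 25 lactol
Conditions: Sia2BH (disiamylborane), THF, 0 °C to rt; then H2O
Reagents that add atoms: none
Why: Disiamylborane reduces γ-lactones to lactols but does not reduce esters, so the isovalerate survives; the hemiacetal center C16 is formed as an equilibrating mixture.

Step 16
Reactants: 25 lactol
Product: 26 lactol acetate benzyl ether
Conditions: Ac2O, pyridine, DMAP (cat.), CH2Cl2, 0 °C
Reagents that add atoms: acetic anhydride CC(=O)OC(C)=O
Why: Acetylation of the equilibrating lactol should occur mainly on the exo hydroxyl (anti to the axial C17 arm), which fixes C16 with the acetate exo as in the target.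

Step 17
Reactants: 26 lactol acetate benzyl ether
Product: 27 C15 alcohol
Conditions: H2 (1 atm), 10% Pd/C, EtOAc, rt
Reagents that add atoms: none
Why: Hydrogenolysis cleaves the benzyl ether under neutral conditions that leave the acetoxy acetal and the ester intact.

Step 18
Reactants: 27 C15 alcohol
Product: 28 target CNP0331370.1
Conditions: Dess–Martin periodinane, NaHCO3, CH2Cl2, 0 °C to rt
Reagents that add atoms: none
Why: Buffered Dess–Martin oxidation gives the aldehyde without acid or base, so the α-stereocenter C14 and the acetoxy acetal are preserved.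

**Compound list**

1 | (+)-sclareolide, (3aR,5aS,9aS,9bR)-3a,6,6,9a-tetramethyldecahydronaphtho[2,1-b]furan-2(1H)-one | O=C1C[C@H]2[C@](C)(O1)CC[C@H]3C(C)(C)CCC[C@]23C | starting material
2 | potassium carboxylate: ring-opened sclareolide salt with 8α-OH and 8β-CH3 | [K+].[O-]C(=O)C[C@H]1[C@](C)(O)CC[C@H]2C(C)(C)CCC[C@]12C | intermediate
3 | methyl 8α-hydroxy ester: methyl 2-[(1R,2R,4aS,8aS)-2-hydroxy-2,5,5,8a-tetramethyldecahydronaphthalen-1-yl]acetate | COC(=O)C[C@H]1[C@](C)(O)CC[C@H]2C(C)(C)CCC[C@]12C | intermediate
4 | exocyclic alkene ester: methyl 2-[(1S,4aS,8aS)-5,5,8a-trimethyl-2-methylidenedecahydronaphthalen-1-yl]acetate | COC(=O)C[C@H]1C(=C)CC[C@H]2C(C)(C)CCC[C@]12C | intermediate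
5 | ozonide: spiro-1,2,4-trioxolane at C8 of 4 | COC(=O)C[C@H]1C3(OCOO3)CC[C@H]2C(C)(C)CCC[C@]12C | intermediate
6 | C8 keto ester: trans-decalin-8-one with 9α-H and the CH2CO2Me arm (C11, C16) on C9 | COC(=O)C[C@H]1C(=O)CC[C@H]2C(C)(C)CCC[C@]12C | intermediate
7 | (E)-but-2-ene-1,4-diol | OC/C=C/CO | starting material
8 | (E)-4-(benzyloxy)but-2-en-1-ol | OC/C=C/COCc1ccccc1 | intermediate
9 | chloromethyl ether of 8 | ClCOC/C=C/COCc1ccccc1 | intermediate
10 | alkoxymethyl phosphonium chloride: {[(E)-4-(benzyloxy)but-2-enyloxy]methyl}triphenylphosphonium chloride | [Cl-].c1ccccc1[P+](c1ccccc1)(c1ccccc1)COC/C=C/COCc1ccccc1 | intermediate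
11 | phosphorus ylide from 10 | c1ccccc1P(c1ccccc1)(c1ccccc1)=COC/C=C/COCc1ccccc1 | intermediate
12 | allyl enol ether: C8=C17H–O–CH2CH=CHCH2OBn, oxygen anti to C9, allyl alkene E | COC(=O)C[C@H]1/C(=C/OC/C=C/COCc3ccccc3)CC[C@H]2C(C)(C)CCC[C@]12C | intermediate
13 | C17 aldehyde: C8 bears β-CHO (C17) and α-C14H(CH2OBn)(CH=CH2), C14 as in the target | COC(=O)C[C@H]1[C@](C=O)([C@H](COCc3ccccc3)C=C)CC[C@H]2C(C)(C)CCC[C@]12C | intermediate
14 | C17 alcohol: 13 with 8β-CH2OH | COC(=O)C[C@H]1[C@](CO)([C@H](COCc3ccccc3)C=C)CC[C@H]2C(C)(C)CCC[C@]12C | intermediate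
15 | isovalerate: 14 acylated at C17–O with 3-methylbutanoyl | COC(=O)C[C@H]1[C@](COC(=O)CC(C)C)([C@H](COCc3ccccc3)C=C)CC[C@H]2C(C)(C)CCC[C@]12C | intermediate
16 | C12 phenyl sulfide: C14–CH2–CH2–SPh | COC(=O)C[C@H]1[C@](COC(=O)CC(C)C)([C@H](COCc3ccccc3)CCSc3ccccc3)CC[C@H]2C(C)(C)CCC[C@]12C | intermediate
17 | α-chloro sulfide: C14–CH2–CHCl–SPh, mixture at C12 | COC(=O)C[C@H]1[C@](COC(=O)CC(C)C)([C@H](COCc3ccccc3)CC(Cl)Sc3ccccc3)CC[C@H]2C(C)(C)CCC[C@]12C | intermediate
18 | vinyl sulfide: C14–CH=CH–SPh, E isomer drawn, E/Z mixture usable | COC(=O)C[C@H]1[C@](COC(=O)CC(C)C)([C@H](COCc3ccccc3)/C=C/Sc3ccccc3)CC[C@H]2C(C)(C)CCC[C@]12C | intermediate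
19 | carboxylic acid: 18 with free C16 acid | OC(=O)C[C@H]1[C@](COC(=O)CC(C)C)([C@H](COCc3ccccc3)/C=C/Sc3ccccc3)CC[C@H]2C(C)(C)CCC[C@]12C | intermediate
20 | acid chloride of 19 | ClC(=O)C[C@H]1[C@](COC(=O)CC(C)C)([C@H](COCc3ccccc3)/C=C/Sc3ccccc3)CC[C@H]2C(C)(C)CCC[C@]12C | intermediate
21 | ketene: C9–C11H=C16=O | O=C=C[C@H]1[C@](COC(=O)CC(C)C)([C@H](COCc3ccccc3)/C=C/Sc3ccccc3)CC[C@H]2C(C)(C)CCC[C@]12C | intermediate
22 | 12-phenylthio cyclobutanone: C16=O bridging C11 and C13 on the β face of ring C, SPh on C12 (either orientation), 14-CH2OBn, 17-isovalerate | O=C1[C@H]2C(Sc4ccccc4)[C@@H]1[C@@H](COCc4ccccc4)[C@]1(COC(=O)CC(C)C)CC[C@H]3C(C)(C)CCC[C@]3(C)[C@@H]21 | intermediate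
23 | cyclobutanone: 22 with C12H2 | O=C1[C@H]2C[C@@H]1[C@@H](COCc4ccccc4)[C@]1(COC(=O)CC(C)C)CC[C@H]3C(C)(C)CCC[C@]3(C)[C@@H]21 | intermediate
24 | γ-lactone: C16(=O)–O–C11 bridging C11 and C13 (6-oxabicyclo[3.2.1]octan-7-one) | O=C1O[C@H]2C[C@@H]1[C@@H](COCc4ccccc4)[C@]1(COC(=O)CC(C)C)CC[C@H]3C(C)(C)CCC[C@]3(C)[C@@H]21 | intermediate
25 | lactol: 16-hydroxy hemiacetal, exo anomer drawn | O[C@H]1O[C@H]2C[C@@H]1[C@@H](COCc4ccccc4)[C@]1(COC(=O)CC(C)C)CC[C@H]3C(C)(C)CCC[C@]3(C)[C@@H]21 | intermediate
26 | lactol acetate benzyl ether: 16-exo-acetoxy, 15-OBn | CC(=O)O[C@H]1O[C@H]2C[C@@H]1[C@@H](COCc4ccccc4)[C@]1(COC(=O)CC(C)C)CC[C@H]3C(C)(C)CCC[C@]3(C)[C@@H]21 | intermediate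
27 | C15 alcohol: 26 with free 15-OH | CC(=O)O[C@H]1O[C@H]2C[C@@H]1[C@@H](CO)[C@]1(COC(=O)CC(C)C)CC[C@H]3C(C)(C)CCC[C@]3(C)[C@@H]21 | intermediate
28 | target CNP0331370.1 | CC(=O)O[C@H]1O[C@H]2C[C@@H]1[C@@H](C=O)[C@]1(COC(=O)CC(C)C)CC[C@H]3C(C)(C)CCC[C@]3(C)[C@@H]21 | target

**Step count and risks**

Total step count: 18. Longest linear sequence: 16 (steps 1–3 and 6–18).

The three steps most likely to fail:

Step 14. The oxygen insertion may discriminate poorly between migration of C11 and of C13, giving the regioisomeric lactone. The fallback sets out from 23 and returns at 24. Condensation of 23 with NH2OH·HCl/NaOAc gives the oximes, of which the isomer with hydroxyl anti to C11, oxime F1, is separated (the other is re-equilibrated with acid). A Beckmann rearrangement (cyanuric chloride and ZnCl2 in catalytic amounts, MeCN) moves the anti carbon C11 to nitrogen stereospecifically and gives lactam F2. Nitrosation (N2O4, NaOAc, CH2Cl2, −20 °C) gives N-nitroso lactam F3, and its thermal nitrosoamide rearrangement (toluene, 80 °C, loss of N2) replaces N by O with retention to give 24.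

Step 12. The aldoketene may dimerize or acylate before it cycloadds. The fallback sets out from 19 and returns at 22. Coupling with pyrrolidine (EDC·HCl, HOBt) gives pyrrolidine amide F4. Treatment with Tf2O and 2,4,6-collidine in ClCH2CH2Cl at reflux forms keteniminium triflate F5, a more electrophilic and non-dimerizing ketene equivalent, which undergoes the same crossed [2+2] to cyclobutaniminium triflate F6. Hydrolysis with aqueous NaHCO3 gives 22.

Step 6. The Wittig step may give the wrong enol ether geometry (and so the C14 epimer after rearrangement), or the ylide may enolize the hindered ketone. The fallback sets out from 4 and returns at 13 through 12. Epoxidation of 4 from the α face (mCPBA) gives 8α,17-epoxide F7, and a Meinwald rearrangement (BF3·OEt2) gives C8 carbaldehyde F8. Acid-catalysed condensation with 8 (TsOH, toluene, removal of water) gives bis-allyl acetal F9. Heating with an acid catalyst at 160 °C expels one equivalent of 8 to form 12 under equilibrating conditions (thermodynamic oxygen-anti-to-C9 isomer), which rearranges in the same pot to 13.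

Further compounds
F1 | step 14 | oxime of 23 with hydroxyl anti to C11 | O/N=C1/[C@H]2C[C@@H]1[C@@H](COCc4ccccc4)[C@]1(COC(=O)CC(C)C)CC[C@H]3C(C)(C)CCC[C@]3(C)[C@@H]21
F2 | step 14 | bridged γ-lactam with N between C16 and C11 | O=C1N[C@H]2C[C@@H]1[C@@H](COCc4ccccc4)[C@]1(COC(=O)CC(C)C)CC[C@H]3C(C)(C)CCC[C@]3(C)[C@@H]21
F3 | step 14 | N-nitroso lactam | O=C1N(N=O)[C@H]2C[C@@H]1[C@@H](COCc4ccccc4)[C@]1(COC(=O)CC(C)C)CC[C@H]3C(C)(C)CCC[C@]3(C)[C@@H]21
F4 | step 12 | pyrrolidine amide of 19 | O=C(N1CCCC1)C[C@H]2[C@](COC(=O)CC(C)C)([C@H](COCc4ccccc4)/C=C/Sc4ccccc4)CC[C@H]3C(C)(C)CCC[C@]23C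
F5 | step 12 | keteniminium triflate | [O-]S(=O)(=O)C(F)(F)F.C1CC[N+](C1)=C=C[C@H]2[C@](COC(=O)CC(C)C)([C@H](COCc4ccccc4)/C=C/Sc4ccccc4)CC[C@H]3C(C)(C)CCC[C@]23C
F6 | step 12 | cyclobutaniminium triflate | [O-]S(=O)(=O)C(F)(F)F.C1(=[N+]5CCCC5)[C@H]2C(Sc4ccccc4)[C@@H]1[C@@H](COCc4ccccc4)[C@]1(COC(=O)CC(C)C)CC[C@H]3C(C)(C)CCC[C@]3(C)[C@@H]21
F7 | step 6 | 8α,17-epoxide of 4 | COC(=O)C[C@H]1[C@@]3(CO3)CC[C@H]2C(C)(C)CCC[C@]12C
F8 | step 6 | C8 carbaldehyde, mixture at C8 | COC(=O)C[C@H]1C(C=O)CC[C@H]2C(C)(C)CCC[C@]12C
F9 | step 6 | bis-allyl acetal of F8 with two units of 8 | COC(=O)C[C@H]1C(C(OC/C=C/COCc3ccccc3)OC/C=C/COCc3ccccc3)CC[C@H]2C(C)(C)CCC[C@]12C
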